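The earlier runs and the new flask are simulated with constants of no real substance; noise was put on by code.

Of the substrate charged to this flask, a large part is missing from the readings. I follow the flask in percent of that charge, and the ledger at 40.0 min reads:

target 3%
other capture product 35%
unread balance 62.0%

| setting | blue | flask |
|---|---|---|
| substrate | 16 mM | 16 mM |
| first nucleophile | 16 mM | 16.0 mM |
| second nucleophile | 64 mM | 64.0 mM |
| remark | the very flask that is asked about, followed so far |  |
| time |  | 2.0 h |

blue run (percent of the substrate charged)

| time / min | target / % | other capture product / % |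
|---|---|---|
| 3.00 | 3 | 6 |
| 10.0 | 2 | 17 |
| 15.0 | 3 | 19 |
| 25.0 | 3 | 29 |
| 40.0 | 3 | 35 |

(each reading ± 2 percentage points)

* ratio of target to other capture product at 1.5 min
* ratio of target to other capture product at 2.0 h
* which of target and other capture product there is more of at 2.0 h

Let r be target over other capture product. If the two nucleophiles compete for one thing, r at a given time should scale with the charge ratio ρ = first nucleophile over second nucleophile:

ρ = 0.250

I call S = r/ρ the selectivity factor. My first round uses the reading at 3.00 min:

r = 0.500, S = 2.00

Going round again with the ledger above: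

r = 0.0857, S = 0.343

So in the readings of this flask S is lower at the last time than at the first, and I use ρ to compare flasks at equal times. With a scatter of 2 percentage points on readings this small, I expect r near 0.500 at 1.5 min and below 0.0857 at 2.0 h.

The forecast gives 0.8 (range 0.3 to 2) and 0.05 (range 0.02 to 0.09), with other capture product ahead, and reads target as “a fast, small burst or fast equilibrium”.

The flask gives 0.952 and 0.00455, with other capture product ahead at 51.5% against 0.234% of target.

    substrate → intermediate (k = 9.96 × 10⁻⁴ s⁻¹)
    first nucleophile + intermediate ⇌ target (K = 300 M⁻¹, k = 2.76 M⁻¹ s⁻¹)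
    second nucleophile + intermediate → other capture product (k = 0.506 M⁻¹ s⁻¹)
    intermediate → solvolysis product (k = 0.0240 s⁻¹)
    substrate ⇌ dormant form (K = 1.41, k = 0.00147 s⁻¹)
    second nucleophile + target → over-reaction product (k = 2.53 × 10⁻⁴ M⁻¹ s⁻¹)

The forecast and the flask part over target, which in this flask peaks at 4.25% after 5.118 min and then falls to 0.234% at 2.0 h. Dividing the flask's ratios by ρ gives S = 3.81 at 1.5 min and S = 0.0182 at 2.0 h. The neighbouring flask, with 6.4 mM of first nucleophile, has ρ = 0.100, so I reckon r = 0.381 and r = 0.00182 for it. That neighbouring flask gives 0.381 at 1.5 min and 0.00178 at 2.0 h.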